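## Retrosynthetic overview

1. Feature: ring B (C1 ketone, C2, C3, C4 diaryl methine, C4a, C8a) contains the four-atom unit C4–C4a–C8a–C1. This is a diarylmethane carbon and a carboxyl-level carbon ortho to each other on ring A, spanned by the two methyl-bearing carbons C2–C3.
2. Endgame, read backwards: the C7 phenol comes from its benzyl ether, (2R) from base equilibration to the all-trans ketone, C2–H from loss of CO2 from a C2 acyl group, and C2–CH3 from methylation of a β-keto imide.
3. Key disconnection: C3–C4 and C1–C2 are made together in an anionic [4+2] annulation (conjugate addition, then Claisen closure) of a C4-lithiated 2-benzylbenzoate with an N-crotonyl oxazolidinone. The extra carbonyl makes C3 electrophilic and C2 nucleophilic, and it carries the chirality.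
4. The benzoate comes from a Negishi coupling of a 2-bromobenzoate (ring A) with 3,4-dimethoxybenzylzinc chloride (ring C). Only ring A bears the ester, so no choice between two similar arenes arises at ring closure.
5. Ring order: rings A and C are bought, and ring B is the only ring made (step 5).

Key step: step 5

Assumption: the imide is taken to react through its lithium-bridged conformer (both carbonyls syn, crotonyl s-cis), the model that links the (S)-auxiliary to (3S); if the open anti conformer reacted instead, the equally available (R)-oxazolidinone would be used in the same steps.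

## Route

Step 1
Reactants: 1 2-bromo-5-hydroxy-4-methoxybenzaldehyde
Product: 2 5-(benzyloxy)-2-bromo-4-methoxybenzaldehyde
Conditions: BnBr, K2CO3, DMF, 25 °C
Reagents that add atoms: benzyl bromide, BrCc1ccccc1
Why: Williamson etherification of the single phenol; the benzyl ether should withstand amide base, carbonate, peroxide and palladium coupling and leaves by hydrogenolysis in the last step.

Step 2
Reactants: 2 5-(benzyloxy)-2-bromo-4-methoxybenzaldehyde
Product: 3 methyl 5-(benzyloxy)-2-bromo-4-methoxybenzoate
Conditions: I2, KOH, MeOH/THF, 0 °C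
Reagents that add atoms: methanol, CO
Why: Oxidative esterification, in which the methyl hemiacetal of the non-enolisable aldehyde is oxidised by hypoiodite formed from I2 and KOH, reaching the ester in one operation and leaving aryl bromide and aryl ethers alone.

Step 3
Reactants: 3 methyl 5-(benzyloxy)-2-bromo-4-methoxybenzoate; 4 3,4-dimethoxybenzyl chloride
Product: 6 methyl 5-(benzyloxy)-2-(3,4-dimethoxybenzyl)-4-methoxybenzoate, via 3,4-dimethoxybenzylzinc chloride 5 (not isolated)
Conditions: 4, Zn dust, LiCl, THF, 25 °C; then 3, Pd(OAc)2 (2 mol%), SPhos (4 mol%), THF, 25 to 50 °C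
Reagents that add atoms: none
Why: Negishi coupling, in which LiCl-assisted zinc insertion into the benzylic chloride gives an ester-tolerant organozinc with little Wurtz coupling, zerovalent palladium inserts into the C–Br bond activated by the ortho ester, and the benzyl group has no β-hydrogen to lose.

Step 4
Reactants: 7 (S)-4-benzyloxazolidin-2-one; 8 (E)-but-2-enoyl chloride
Product: 10 (S)-4-benzyl-3-[(E)-but-2-enoyl]oxazolidin-2-one, via N-lithio oxazolidinone 9 (not isolated)
Conditions: n-BuLi, THF, −78 °C; then 8, −78 to 0 °C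
Reagents that add atoms: none
Why: N-Acylation of the lithiated oxazolidinone with the acid chloride at low temperature, which touches neither the auxiliary stereocentre nor the E double bond.

Step 5
Reactants: 6 methyl 5-(benzyloxy)-2-(3,4-dimethoxybenzyl)-4-methoxybenzoate; 10 (S)-4-benzyl-3-[(E)-but-2-enoyl]oxazolidin-2-one
Product: 14 (S)-4-benzyl-3-[(2R,3S,4R)-7-(benzyloxy)-4-(3,4-dimethoxyphenyl)-6-methoxy-3-methyl-1-oxo-1,2,3,4-tetrahydronaphthalene-2-carbonyl]oxazolidin-2-one, via C4-lithiated benzoate 11 (not isolated), via Michael adduct lithium enolate 12 (not isolated), via lithium enolate of the keto imide 13 (not isolated)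
Conditions: LiN(i-Pr)2 (1.05 equiv), THF, −78 °C; then 10 (1.2 equiv), −78 to 0 °C; then AcOH
Reagents that add atoms: none
Why: LiN(i-Pr)2 removes a C4 proton, acidified by both arenes and by the ortho ester, to give the lithium dienolate 11 (an o-quinodimethane-type ester enolate with the ring C aryl turned outward, away from the C(OMe)OLi group), C4 of which adds to the β-carbon of 10 (C3–C4 bond), after which the Z imide enolate 12 attacks the adjacent ester carbon (C1–C2 bond), methoxide leaves and deprotonates C2 to give 13, so that the retro-Michael path is shut. The closest known reaction is the Staunton–Weinreb annulation, the tandem Michael–Dieckmann reaction of laterally lithiated o-toluates (secondary benzylic anions included) with crotonates and enones, while face control by N-enoyl oxazolidinones is established for conjugate additions and for chelated Diels–Alder reactions. Ring B closes in a 6-(enolexo)-exo-trig Claisen condensation. C3 is controlled by the auxiliary: lithium bridges the two imide carbonyls, the crotonyl group lies s-cis, the benzyl group on the oxazolidinone covers one face, and attack on the open face of the (S)-imide gives (3S). C4 is fixed relative to C3 in the same bond-forming event, since the lithium that ties the dienolate oxygen to the imide oxygens enforces an endo, [4+2]-like array in which the outward aryl group and the β-methyl group come out trans (4R), whereas C2 (formed trans to C3) is labile and is reset in step 8. The step needs 1,4- over 1,2-addition and addition over γ-deprotonation of 10, which the soft delocalised carbanion, the absence of excess amide base and the low temperature should secure, and any minor isomer is removable at this stage because the auxiliary makes all isomers diastereomeric.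

Step 6
Reactants: 14 the β-keto imide of step 5
Product: 15 (S)-4-benzyl-3-[(3S,4R)-7-(benzyloxy)-4-(3,4-dimethoxyphenyl)-6-methoxy-2,3-dimethyl-1-oxo-1,2,3,4-tetrahydronaphthalene-2-carbonyl]oxazolidin-2-one (C2 configuration open)
Conditions: MeI, K2CO3, acetone, 40 °C
Reagents that add atoms: iodomethane, CI
Why: C-Alkylation of a β-dicarbonyl enolate with the soft electrophile MeI, as is routine for 2-acyl-1-tetralones; it ends at monomethylation because no C2–H remains, it exposes the imide carbonyl for step 7 by blocking enolisation, and the configuration of the quaternary C2 is of no consequence since it is erased in step 7.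

Step 7
Reactants: 15 the C2-methylated β-keto imide
Product: 18 (3S,4R)-7-(benzyloxy)-4-(3,4-dimethoxyphenyl)-6-methoxy-2,3-dimethyl-3,4-dihydronaphthalen-1(2H)-one (C2 epimer mixture), via peroxy acid 16 (not isolated), via beta-keto acid 17 (not isolated)
Conditions: LiOH, H2O2, THF/H2O, 0 °C; Na2SO3; HCl to pH 2; toluene, 80 °C
Reagents that add atoms: none
Why: Hydroperoxide cleavage of an N-acyl oxazolidinone at the exocyclic carbonyl followed by thermal decarboxylation of the β-keto acid through its cyclic six-centre transition state; C–C cleavage at the same carbonyl would give the same ketone, C3 and C4 are not acidic under these conditions, and protonation of the enol leaves C2 as an epimer mixture.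

Step 8
Reactants: 18 the ketone as C2 epimer mixture
Product: 19 (2R,3S,4R)-7-(benzyloxy)-4-(3,4-dimethoxyphenyl)-6-methoxy-2,3-dimethyl-3,4-dihydronaphthalen-1(2H)-one (O-benzyl epischisandrone)
Conditions: DBU, toluene, 60 °C
Reagents that add atoms: none
Why: Thermodynamic epimerisation through the enolate, in which only C2–H is acidic enough for DBU and the all-trans isomer, able to place the C2 methyl, C3 methyl and C4 aryl groups all (pseudo)equatorial on the half-chair, should dominate and so set (2R); residual cis epimer can be separated and resubmitted.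

Step 9
Reactants: 19 O-benzyl epischisandrone
Product: 20 epischisandrone, (2R,3S,4R)-4-(3,4-dimethoxyphenyl)-7-hydroxy-6-methoxy-2,3-dimethyl-3,4-dihydronaphthalen-1(2H)-one
Conditions: H2 (1 atm), 10% Pd/C, EtOAc, 25 °C
Reagents that add atoms: none
Why: Hydrogenolysis of the aryl benzyl ether, which under neutral conditions at 1 atm should outrun reduction of the electron-rich aryl ketone and cannot epimerise C2.

## Compound list

1 | 2-bromo-5-hydroxy-4-methoxybenzaldehyde | COc1cc(Br)c(C=O)cc1O | starting material
2 | 5-(benzyloxy)-2-bromo-4-methoxybenzaldehyde | COc1cc(Br)c(C=O)cc1OCc1ccccc1 | intermediate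
3 | methyl 5-(benzyloxy)-2-bromo-4-methoxybenzoate | COC(=O)c1cc(OCc2ccccc2)c(OC)cc1Br | intermediate
4 | 3,4-dimethoxybenzyl chloride | COc1ccc(CCl)cc1OC | starting material
5 | 3,4-dimethoxybenzylzinc chloride (not isolated) | COc1ccc(C[Zn]Cl)cc1OC | intermediate
6 | methyl 5-(benzyloxy)-2-(3,4-dimethoxybenzyl)-4-methoxybenzoate | COC(=O)c1cc(OCc2ccccc2)c(OC)cc1Cc1ccc(OC)c(OC)c1 | intermediate
7 | (S)-4-benzyloxazolidin-2-one | O=C1OC[C@H](Cc2ccccc2)N1 | starting material
8 | (E)-but-2-enoyl chloride | C/C=C/C(=O)Cl | starting material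
9 | N-lithio (S)-4-benzyloxazolidin-2-one (not isolated) | [Li]N1[C@@H](Cc2ccccc2)COC1=O | intermediate
10 | (S)-4-benzyl-3-[(E)-but-2-enoyl]oxazolidin-2-one | C/C=C/C(=O)N1[C@@H](Cc2ccccc2)COC1=O | intermediate
11 | C4-lithiated 6, drawn as the benzylic lithium compound (not isolated) | COC(=O)c1cc(OCc2ccccc2)c(OC)cc1C([Li])c1ccc(OC)c(OC)c1 | intermediate
12 | lithium Z-enolate of (S)-4-benzyl-3-{(3S,4R)-4-[4-(benzyloxy)-5-methoxy-2-(methoxycarbonyl)phenyl]-4-(3,4-dimethoxyphenyl)-3-methylbutanoyl}oxazolidin-2-one (not isolated) | [Li]O/C(=C\[C@@H](C)[C@@H](c1cc(OC)c(OCc2ccccc2)cc1C(=O)OC)c1ccc(OC)c(OC)c1)N1[C@@H](Cc2ccccc2)COC1=O | intermediate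
13 | lithium C1–C2 enolate of 14 (not isolated) | COc1cc2c(cc1OCc1ccccc1)C(O[Li])=C(C(=O)N1[C@@H](Cc3ccccc3)COC1=O)[C@@H](C)[C@@H]2c1ccc(OC)c(OC)c1 | intermediate
14 | (S)-4-benzyl-3-[(2R,3S,4R)-7-(benzyloxy)-4-(3,4-dimethoxyphenyl)-6-methoxy-3-methyl-1-oxo-1,2,3,4-tetrahydronaphthalene-2-carbonyl]oxazolidin-2-one | COc1cc2c(cc1OCc1ccccc1)C(=O)[C@H](C(=O)N1[C@@H](Cc3ccccc3)COC1=O)[C@@H](C)[C@@H]2c1ccc(OC)c(OC)c1 | intermediate
15 | (S)-4-benzyl-3-[(3S,4R)-7-(benzyloxy)-4-(3,4-dimethoxyphenyl)-6-methoxy-2,3-dimethyl-1-oxo-1,2,3,4-tetrahydronaphthalene-2-carbonyl]oxazolidin-2-one, C2 configuration open | COc1cc2c(cc1OCc1ccccc1)C(=O)C(C)(C(=O)N1[C@@H](Cc3ccccc3)COC1=O)[C@@H](C)[C@@H]2c1ccc(OC)c(OC)c1 | intermediate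
16 | (3S,4R)-7-(benzyloxy)-4-(3,4-dimethoxyphenyl)-6-methoxy-2,3-dimethyl-1-oxo-1,2,3,4-tetrahydronaphthalene-2-carboperoxoic acid (not isolated) | COc1cc2c(cc1OCc1ccccc1)C(=O)C(C)(C(=O)OO)[C@@H](C)[C@@H]2c1ccc(OC)c(OC)c1 | intermediate
17 | (3S,4R)-7-(benzyloxy)-4-(3,4-dimethoxyphenyl)-6-methoxy-2,3-dimethyl-1-oxo-1,2,3,4-tetrahydronaphthalene-2-carboxylic acid (not isolated) | COc1cc2c(cc1OCc1ccccc1)C(=O)C(C)(C(=O)O)[C@@H](C)[C@@H]2c1ccc(OC)c(OC)c1 | intermediate
18 | (3S,4R)-7-(benzyloxy)-4-(3,4-dimethoxyphenyl)-6-methoxy-2,3-dimethyl-3,4-dihydronaphthalen-1(2H)-one, C2 epimer mixture | COc1cc2c(cc1OCc1ccccc1)C(=O)C(C)[C@@H](C)[C@@H]2c1ccc(OC)c(OC)c1 | intermediate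
19 | (2R,3S,4R)-7-(benzyloxy)-4-(3,4-dimethoxyphenyl)-6-methoxy-2,3-dimethyl-3,4-dihydronaphthalen-1(2H)-one | COc1cc2c(cc1OCc1ccccc1)C(=O)[C@H](C)[C@@H](C)[C@@H]2c1ccc(OC)c(OC)c1 | intermediate
20 | epischisandrone, (2R,3S,4R)-4-(3,4-dimethoxyphenyl)-7-hydroxy-6-methoxy-2,3-dimethyl-3,4-dihydronaphthalen-1(2H)-one | COc1cc2c(cc1O)C(=O)[C@H](C)[C@@H](C)[C@@H]2c1ccc(OC)c(OC)c1 | target

## Step count

Total step count: 9.
Longest linear sequence: 8 steps (steps 1, 2, 3, 5, 6, 7, 8, 9; 1 → 2 → 3 → 6 → 14 → 15 → 18 → 19 → 20). Step 4 is a one-step side branch.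

## Steps most likely to fail

**Step 5.**
- Risk: three processes may spoil it.
  - Proton transfer from the γ-methyl group of the imide to the carbanion.
  - A slow Claisen closure at the electron-rich benzoate, so that the imide enolate reverts by retro-Michael cleavage or fragments on warming.
  - Weak facial bias if lithium does not hold the imide in the bridged conformer.
- Fallback (sets out from 6, comes back at 19): auxiliary control is given up and the enantiomers are separated late.
  - Compound 6 is lithiated as before and annulated with methyl (E)-but-2-enoate. This is the classical, less γ-acidic acceptor of this annulation, and its enolate tolerates warming to 0 °C. It gives the racemic methyl 3,4-trans β-keto ester F1.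
  - K2CO3 and MeI in acetone then give the racemic 2-methyl β-keto ester F2.
  - Krapcho demethoxycarbonylation (LiCl, wet DMSO, 150 °C) gives the racemic ketone epimer mixture F3.
  - DBU in toluene gives the racemic all-trans ketone F4.
  - Preparative chromatography on a cellulose tris(3,5-dimethylphenylcarbamate) stationary phase delivers the (2R,3S,4R) enantiomer, which is 19 and enters step 9.

**Step 7.**
- Risk: the exocyclic imide carbonyl sits on a quaternary carbon. Hydroperoxide may therefore turn to the carbamate carbonyl (opening of the oxazolidinone ring) or to the C1 ketone (retro-Claisen or oxidative opening of ring B).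
- Fallback (sets out from 14, comes back at 18): the acyl group is exchanged before quaternisation and is later removed by dealkylative decarboxylation, in which no nucleophile has to reach a hindered carbonyl.
  - Heating 14 with MeOH and catalytic DMAP in toluene should release the auxiliary and give the methyl β-keto ester F5. This is the exchange typical of enolisable β-keto acyl compounds, running through the acylketene.
  - K2CO3 and MeI give the 2-methyl β-keto ester F6.
  - LiCl in wet DMSO at 150 °C (SN2 attack of chloride at the O-methyl group, then loss of CO2) gives 18, which continues with step 8.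

**Step 6.**
- Risk: O-methylation or sluggish alkylation, since C2 is flanked by the C3 methine and by a bulky imide that is twisted out of the enolate plane.
- Fallback (sets out from 14, comes back at 18): the order of events is reversed and C2 is set by kinetic enolate alkylation.
  - LiOH and H2O2 act on the less hindered tertiary imide 14. After Na2SO3, acidification and warming, the sequence runs through the peroxy acid F7 and the β-keto acid F8 to the 2-unsubstituted tetralone F9.
  - Deprotonation of F9 with LiN(SiMe3)2 (1.0 equiv, THF, −78 °C) and addition of MeI should bring the methyl group in by axial attack anti to the C3 methyl group. This gives 18 enriched in the trans epimer, and step 8 completes the convergence.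

## Further compounds

F1 | step 5 | racemic methyl (2R*,3S*,4R*)-7-(benzyloxy)-4-(3,4-dimethoxyphenyl)-6-methoxy-3-methyl-1-oxo-1,2,3,4-tetrahydronaphthalene-2-carboxylate | COc1cc2c(cc1OCc1ccccc1)C(=O)[C@H](C(=O)OC)[C@@H](C)[C@@H]2c1ccc(OC)c(OC)c1.COc1cc2c(cc1OCc1ccccc1)C(=O)[C@@H](C(=O)OC)[C@H](C)[C@H]2c1ccc(OC)c(OC)c1
F2 | step 5 | racemic methyl (3S*,4R*)-7-(benzyloxy)-4-(3,4-dimethoxyphenyl)-6-methoxy-2,3-dimethyl-1-oxo-1,2,3,4-tetrahydronaphthalene-2-carboxylate, C2 open | COc1cc2c(cc1OCc1ccccc1)C(=O)C(C)(C(=O)OC)[C@@H](C)[C@@H]2c1ccc(OC)c(OC)c1.COc1cc2c(cc1OCc1ccccc1)C(=O)C(C)(C(=O)OC)[C@H](C)[C@H]2c1ccc(OC)c(OC)c1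
F3 | step 5 | racemic (3S*,4R*)-7-(benzyloxy)-4-(3,4-dimethoxyphenyl)-6-methoxy-2,3-dimethyl-3,4-dihydronaphthalen-1(2H)-one, C2 epimer mixture | COc1cc2c(cc1OCc1ccccc1)C(=O)C(C)[C@@H](C)[C@@H]2c1ccc(OC)c(OC)c1.COc1cc2c(cc1OCc1ccccc1)C(=O)C(C)[C@H](C)[C@H]2c1ccc(OC)c(OC)c1
F4 | step 5 | racemic (2R*,3S*,4R*)-7-(benzyloxy)-4-(3,4-dimethoxyphenyl)-6-methoxy-2,3-dimethyl-3,4-dihydronaphthalen-1(2H)-one | COc1cc2c(cc1OCc1ccccc1)C(=O)[C@H](C)[C@@H](C)[C@@H]2c1ccc(OC)c(OC)c1.COc1cc2c(cc1OCc1ccccc1)C(=O)[C@@H](C)[C@H](C)[C@H]2c1ccc(OC)c(OC)c1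
F5 | step 7 | methyl (2R,3S,4R)-7-(benzyloxy)-4-(3,4-dimethoxyphenyl)-6-methoxy-3-methyl-1-oxo-1,2,3,4-tetrahydronaphthalene-2-carboxylate | COc1cc2c(cc1OCc1ccccc1)C(=O)[C@H](C(=O)OC)[C@@H](C)[C@@H]2c1ccc(OC)c(OC)c1
F6 | step 7 | methyl (3S,4R)-7-(benzyloxy)-4-(3,4-dimethoxyphenyl)-6-methoxy-2,3-dimethyl-1-oxo-1,2,3,4-tetrahydronaphthalene-2-carboxylate, C2 open | COc1cc2c(cc1OCc1ccccc1)C(=O)C(C)(C(=O)OC)[C@@H](C)[C@@H]2c1ccc(OC)c(OC)c1
F7 | step 6 | (2R,3S,4R)-7-(benzyloxy)-4-(3,4-dimethoxyphenyl)-6-methoxy-3-methyl-1-oxo-1,2,3,4-tetrahydronaphthalene-2-carboperoxoic acid | COc1cc2c(cc1OCc1ccccc1)C(=O)[C@H](C(=O)OO)[C@@H](C)[C@@H]2c1ccc(OC)c(OC)c1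
F8 | step 6 | (2R,3S,4R)-7-(benzyloxy)-4-(3,4-dimethoxyphenyl)-6-methoxy-3-methyl-1-oxo-1,2,3,4-tetrahydronaphthalene-2-carboxylic acid | COc1cc2c(cc1OCc1ccccc1)C(=O)[C@H](C(=O)O)[C@@H](C)[C@@H]2c1ccc(OC)c(OC)c1
F9 | step 6 | (3R,4R)-7-(benzyloxy)-4-(3,4-dimethoxyphenyl)-6-methoxy-3-methyl-3,4-dihydronaphthalen-1(2H)-one | COc1cc2c(cc1OCc1ccccc1)C(=O)C[C@@H](C)[C@@H]2c1ccc(OC)c(OC)c1
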